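The constants of this flask are hidden, so you work from Sunday's run.

the same everywhere: left-handed substrate 0.050 M; right-handed substrate 0.050 M; gas 3.5 mM (held)

| run | free catalyst | racemization catalyst | remark | time |
|---|---|---|---|---|
| Sunday's | 1 mM | 2.8 mM | run made earlier |  |
| flask | 1.0 mM | 5.5 mM |  | 5.0 h |

Sunday's run (percent of the left-handed substrate and right-handed substrate together charged)

| time / min | left-handed product / % | right-handed product / % | left-handed substrate / % |
|---|---|---|---|
| 5.00 | 1.5 | 1.2 | 47.1 |
| 12.0 | 7.8 | 1.4 | 45.0 |
| 25.0 | 15.5 | 8.8 | 37.4 |
| 60.0 | 24.7 | 16.4 | 28.3 |

(each reading ± 1 percentage point)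

* left-handed product and right-handed product together, in percent of the left-handed substrate and right-handed substrate charged together, at 5.0 h
* excess of left-handed product over right-handed product in the product at 5.0 h
* whether the exchange between left-handed substrate and right-handed substrate keeps pace with the reaction: how far the product's excess at 5.0 h gets from its value without exchange to its value with instant exchange (above 80% keeps pace, below 20% hardly takes part, else lags behind)

- free catalyst is single-handed; left-handed substrate and right-handed substrate are mirror images of each other, charged as a racemate, each of them at the stated concentration
- at the start none of the gas is in solution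
- an excess is below zero if the other one leads
- no earlier run changes the charge of racemization catalyst; that part of a forecast is a guess

Add both products, subtract them from the charge, and follow what is left of the two substrates together. Call this the pair; it is your limiting reagent. On Sunday:

left of the pair: 75.7% at 25.0 min, 58.9% at 60.0 min

tail rate = ln(first / second) / 35.0 min = 0.00717 min⁻¹

The tail rate is the fraction of the pair lost per minute late in the run, a pseudo-first-order constant, and it is a reading with the scatter of its readings.

Now turn the settings. Free catalyst stands at 1.0 mM here and 1 mM on Sunday, so by hand the tail rate stays. Racemization catalyst goes to 5.5 mM, twice Sunday's 2.8 mM. By hand that feeds the excess, and it is a guess, since Sunday's run shows a single charge. The total you leave alone: at 60.0 min on Sunday the left-handed substrate already read half of the pair. Time goes from 60.0 min to 5.0 h, so run the tail rate on from the last reading. This is my reckoning: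

loss number = ln(charged / left at 60.0 min) + tail rate × 240 min = 2.25

yield = 1 − exp(−loss number) = 89.5%

It assumes the fall in rate has stopped by 60.0 min, so treat it as a high reckoning.

The forecast reads that fall differently, as “the catalyst dies with a lifetime of about 30 min”. It gives 49%, lower than mine, with an excess of 22% and exchange that lags behind.

The flask gives 84.4%, an excess of 26.4%, and exchange that keeps pace, 92% of the way.

    gas ⇌ reagent, rate k1*(csat - [reagent]) (kL = 0.0120 s⁻¹)
    free catalyst ⇌ dormant form (K = 2.80, k = 5.30 × 10⁻⁴ s⁻¹)
    left-handed substrate + racemization catalyst ⇌ right-handed substrate + racemization catalyst, rate k3*[racemization catalyst]*[left-handed substrate] forward; the back reaction follows from the equilibrium constant (k = 0.170 L mol⁻¹ s⁻¹)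
    reagent + free catalyst + left-handed substrate → free catalyst + left-handed product (k = 140 L² mol⁻² s⁻¹)
    reagent → decomposition product (k = 5.10 × 10⁻⁶ s⁻¹)
    reagent + free catalyst + right-handed substrate → free catalyst + right-handed product (k = 79.0 L² mol⁻² s⁻¹)

So 15.6% of the pair is left in the flask at 5.0 h, against my 10.5%. In the flask, free catalyst stands at 26.4% of the catalyst charged at 2.50 h and 26.3% at 5.00 h, with 73.7% as dormant form. Take the neighbour flask with 6.0 × 10⁻⁴ M of free catalyst, and scale the tail rate by the charge, to 0.00430 min⁻¹, and the whole loss number with it, to 1.35. The reckoning gives 74.1%, and that neighbour flask gives 68.5%.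

(The data are calculated with constants of no real substance, and the scatter is random.)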